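## Retrosynthetic overview

- The cyclohexene (ring A) is numbered C1 (CH3-bearing sp2 carbon), C2 (=CH), C3 (chalcone-bearing aryl), C4 (aroyl), C5 (4-hydroxyphenyl), C6 (CH2). The target is (3S,4S,5S): 3,4-trans and 4,5-cis. An E-enone cannot give 4,5-cis directly, so the target is reached as the C4 epimer of an endo Diels–Alder adduct; the last operations are base equilibration at C4 (the only enolisable stereocentre) and global acetal removal.
- Ring A, the only ring formed, comes from an endo [4+2] between a 2'-hydroxychalcone dienophile (bis-MOM isobavachalcone) and an (E)-1-aryl-3-methylbutadiene (dehydroprenyl chalcone). This sets C3, C4 and C5 in one step (3,4-cis, 4,5-trans).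
- Absolute configuration: the two phenol oxygens flanking the diene are masked as menthyloxymethyl acetals made from (−)-menthol. The cycloadducts are therefore diastereomers; the (3S,4R,5S) one is carried on, and the menthyl units leave with the MOM groups.
- Dienophile: resacetophenone by C-prenylation, mono-MOM protection, Claisen–Schmidt. Diene: resacetophenone by C3 iodination, acetalisation, Claisen–Schmidt, Suzuki coupling with a dienylboronate made by enyne hydroboration.

Assumption: the two MOM-protected benzaldehydes and (−)-chloromethyl menthyl ether are bought as catalogue chemicals; "menthyl" always means (1R,2S,5R)-menthyl and "menthyloxymethoxy" means ArO–CH2–O–menthyl.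

## Route

Step 1
Reactants: 1 1-(2,4-dihydroxyphenyl)ethanone; 2 1-bromo-3-methylbut-2-ene
Product: 3 1-[2,4-dihydroxy-3-(3-methylbut-2-enyl)phenyl]ethanone
Conditions: KOH (2 equiv, 10% aq), 0 °C to rt; then 1 M HCl; chromatography
Reagents that add atoms: none
Why: C-alkylation of the resorcinolate in water goes mainly to C3, the carbon ortho to both oxygens (direct C-prenylation, modest yield, separated from the 5-prenyl and O-prenyl isomers); no stereocentre.

Step 2
Reactants: 3 1-[2,4-dihydroxy-3-(3-methylbut-2-enyl)phenyl]ethanone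
Product: 4 1-[2-hydroxy-4-(methoxymethoxy)-3-(3-methylbut-2-enyl)phenyl]ethanone
Conditions: MOMCl (1.1 equiv), K2CO3, acetone, rt
Reagents that add atoms: chloromethyl methyl ether (COCCl)
Why: Williamson-type O-alkylation; the 2-OH is held in a hydrogen bond to the acetyl carbonyl, so only the 4-OH reacts under mild base.

Step 3
Reactants: 4 1-[2-hydroxy-4-(methoxymethoxy)-3-(3-methylbut-2-enyl)phenyl]ethanone; 5 4-(methoxymethoxy)benzaldehyde
Product: 7 (E)-1-[2-hydroxy-4-(methoxymethoxy)-3-(3-methylbut-2-enyl)phenyl]-3-[4-(methoxymethoxy)phenyl]prop-2-en-1-one, via aldol adduct 6 (not isolated)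
Conditions: KOH (3 equiv), EtOH/H2O, rt, 36 h; then 1 M HCl to pH 6 at 0 °C
Reagents that add atoms: none
Why: Claisen–Schmidt aldol condensation; E1cB dehydration of the aldol gives the more stable E-enone, and the chelated 2'-OH needed to activate the dienophile stays free.

Step 4
Reactants: 1 1-(2,4-dihydroxyphenyl)ethanone
Product: 8 1-(2,4-dihydroxy-3-iodophenyl)ethanone
Conditions: I2 (0.4 equiv), HIO3 (0.2 equiv), EtOH/H2O, rt
Reagents that add atoms: iodine ([I][I]); iodic acid (OI(=O)=O)
Why: Electrophilic aromatic iodination at C3, the position activated by both ortho hydroxyl groups; this is the established regiochemistry for resacetophenone.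

Step 5
Reactants: 8 1-(2,4-dihydroxy-3-iodophenyl)ethanone; 9 (−)-chloromethyl menthyl ether (chloromethyl ether of (1R,2S,5R)-menthol)
Product: 10 1-[3-iodo-2,4-bis(menthyloxymethoxy)phenyl]ethanone
Conditions: NaH (2.5 equiv), 9 (2.4 equiv), DMF, 0 °C to rt
Reagents that add atoms: none
Why: Double O-alkylation of the bis-phenoxide gives base-stable MOM-type acetals that block the future chalcone 2'-OH (so this enone cannot later act as dienophile) and place two enantiopure menthyl units beside the future C3 aryl; the menthyl stereocentres are not touched.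

Step 6
Reactants: 10 1-[3-iodo-2,4-bis(menthyloxymethoxy)phenyl]ethanone; 11 2,4-bis(methoxymethoxy)benzaldehyde
Product: 13 (E)-3-[2,4-bis(methoxymethoxy)phenyl]-1-[3-iodo-2,4-bis(menthyloxymethoxy)phenyl]prop-2-en-1-one, via aldol adduct 12 (not isolated)
Conditions: KOH (3 equiv), EtOH, rt, 48 h; then 1 M HCl to pH 6 at 0 °C
Reagents that add atoms: none
Why: Claisen–Schmidt aldol condensation to the E-chalcone; acetals and the aryl iodide are inert to hydroxide.

Step 7
Reactants: 14 2-methylbut-1-en-3-yne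
Product: 15 4,4,5,5-tetramethyl-2-[(1E)-3-methylbuta-1,3-dienyl]-1,3,2-dioxaborolane
Conditions: pinacolborane (1.05 equiv), (C5H5)2Zr(H)Cl (5 mol%), Et3N (10 mol%), neat, 60 °C
Reagents that add atoms: pinacolborane (CC1(C)OBOC1(C)C)
Why: Zirconium-catalysed syn hydroboration of the terminal alkyne (faster than the 1,1-disubstituted alkene) puts boron on the terminal carbon and gives the E-dienylboronate.

Step 8
Reactants: 13 (E)-3-[2,4-bis(methoxymethoxy)phenyl]-1-[3-iodo-2,4-bis(menthyloxymethoxy)phenyl]prop-2-en-1-one; 15 4,4,5,5-tetramethyl-2-[(1E)-3-methylbuta-1,3-dienyl]-1,3,2-dioxaborolane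
Product: 16 (E)-3-[2,4-bis(methoxymethoxy)phenyl]-1-{2,4-bis(menthyloxymethoxy)-3-[(1E)-3-methylbuta-1,3-dienyl]phenyl}prop-2-en-1-one
Conditions: Pd(OAc)2 (5 mol%), SPhos (10 mol%), K3PO4, toluene/H2O 10:1, 70 °C
Reagents that add atoms: none
Why: Suzuki–Miyaura coupling; the electron-rich biarylphosphine copes with the di-ortho-substituted aryl iodide and the E geometry of the boronate is retained.

Step 9
Reactants: 7 (E)-1-[2-hydroxy-4-(methoxymethoxy)-3-(3-methylbut-2-enyl)phenyl]-3-[4-(methoxymethoxy)phenyl]prop-2-en-1-one; 16 (E)-3-[2,4-bis(methoxymethoxy)phenyl]-1-{2,4-bis(menthyloxymethoxy)-3-[(1E)-3-methylbuta-1,3-dienyl]phenyl}prop-2-en-1-one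
Product: 17 endo cycloadduct, ring A (3S,4R,5S), 3,4-cis and 4,5-trans (full structure in the compound list)
Conditions: 7 (1.0 equiv), 16 (1.2 equiv), Ag nanoparticles on SiO2 (0.5 mol% Ag), CH2Cl2, 50 °C, 48 h; SiO2 chromatography then preparative HPLC
Reagents that add atoms: none
Why: Silver-nanoparticle-catalysed Diels–Alder cycloaddition of the 2'-hydroxychalcone forms ring A with ortho/para regiochemistry; the E-enone fixes C4/C5 trans and the endo transition state puts the aroyl group cis to the C3 aryl, and because the diene carries the enantiopure menthyl acetals the (3S,4R,5S) and (3R,4S,5R) endo adducts (and the exo pair) are diastereomers that are separated, so C3 and C5 are secured by correlation with the (−)-menthol stereocentres.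

Step 10
Reactants: 17 endo cycloadduct, ring A (3S,4R,5S)
Product: 19 (3S,4S,5S) C4 epimer of 17 (3,4-trans 4,5-cis; protecting groups unchanged), via dipotassium enolate 18 (not isolated)
Conditions: KOC(CH3)3 (3 equiv), (CH3)3COH/THF 1:1, 50 °C, 12 h; then 1 M HCl to pH 6 at 0 °C; chromatography, recovered 17 resubmitted
Reagents that add atoms: none
Why: Reversible enolisation of the only acidic stereocentre (C4, alpha to the ketone) equilibrates 17 with its C4 epimer, in which the aroyl group is trans to the bulky di-ortho-substituted C3 aryl and cis to the C5 aryl while C3 and C5 are untouched; the equilibrium position is not known, so the epimers are separated and 17 is recycled.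

Step 11
Reactants: 19 (3S,4S,5S) hexa-acetal
Product: 20 CNP0218862.3
Conditions: 3 M HCl (aq)/MeOH/THF, 40 °C, 2–4 h, monitored; reverse-phase chromatography
Reagents that add atoms: none
Why: Acid-catalysed acetal methanolysis removes the four MOM and two menthyloxymethyl groups together under conditions mild enough to spare the prenyl group, both enones, the ring A alkene and the three stereocentres.

## Compound list

1 | 1-(2,4-dihydroxyphenyl)ethanone (resacetophenone) | CC(=O)c1ccc(O)cc1O | starting material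
2 | 1-bromo-3-methylbut-2-ene (prenyl bromide) | CC(C)=CCBr | starting material
3 | 1-[2,4-dihydroxy-3-(3-methylbut-2-enyl)phenyl]ethanone | CC(=O)c1ccc(O)c(CC=C(C)C)c1O | intermediate
4 | 1-[2-hydroxy-4-(methoxymethoxy)-3-(3-methylbut-2-enyl)phenyl]ethanone | CC(=O)c1ccc(OCOC)c(CC=C(C)C)c1O | intermediate
5 | 4-(methoxymethoxy)benzaldehyde | COCOc1ccc(C=O)cc1 | starting material
6 | aldol adduct, 3-hydroxy-1-[2-hydroxy-4-(methoxymethoxy)-3-(3-methylbut-2-enyl)phenyl]-3-[4-(methoxymethoxy)phenyl]propan-1-one (either carbinol configuration) | COCOc1ccc(C(O)CC(=O)c2ccc(OCOC)c(CC=C(C)C)c2O)cc1 | intermediate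
7 | (E)-1-[2-hydroxy-4-(methoxymethoxy)-3-(3-methylbut-2-enyl)phenyl]-3-[4-(methoxymethoxy)phenyl]prop-2-en-1-one | COCOc1ccc(/C=C/C(=O)c2ccc(OCOC)c(CC=C(C)C)c2O)cc1 | intermediate
8 | 1-(2,4-dihydroxy-3-iodophenyl)ethanone | CC(=O)c1ccc(O)c(I)c1O | intermediate
9 | (−)-chloromethyl menthyl ether, chloromethyl ether of (1R,2S,5R)-menthol | ClCO[C@@H]1C[C@H](C)CC[C@H]1C(C)C | starting material
10 | 1-[3-iodo-2,4-bis(menthyloxymethoxy)phenyl]ethanone | CC(=O)c1ccc(OCO[C@@H]2C[C@H](C)CC[C@H]2C(C)C)c(I)c1OCO[C@@H]3C[C@H](C)CC[C@H]3C(C)C | intermediate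
11 | 2,4-bis(methoxymethoxy)benzaldehyde | COCOc1ccc(C=O)c(OCOC)c1 | starting material
12 | aldol adduct, 3-[2,4-bis(methoxymethoxy)phenyl]-3-hydroxy-1-[3-iodo-2,4-bis(menthyloxymethoxy)phenyl]propan-1-one (either carbinol configuration) | COCOc1ccc(C(O)CC(=O)c2ccc(OCO[C@@H]3C[C@H](C)CC[C@H]3C(C)C)c(I)c2OCO[C@@H]4C[C@H](C)CC[C@H]4C(C)C)c(OCOC)c1 | intermediate
13 | (E)-3-[2,4-bis(methoxymethoxy)phenyl]-1-[3-iodo-2,4-bis(menthyloxymethoxy)phenyl]prop-2-en-1-one | COCOc1ccc(/C=C/C(=O)c2ccc(OCO[C@@H]3C[C@H](C)CC[C@H]3C(C)C)c(I)c2OCO[C@@H]4C[C@H](C)CC[C@H]4C(C)C)c(OCOC)c1 | intermediate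
14 | 2-methylbut-1-en-3-yne | C=C(C)C#C | starting material
15 | 4,4,5,5-tetramethyl-2-[(1E)-3-methylbuta-1,3-dienyl]-1,3,2-dioxaborolane | C=C(C)/C=C/B1OC(C)(C)C(C)(C)O1 | intermediate
16 | (E)-3-[2,4-bis(methoxymethoxy)phenyl]-1-{2,4-bis(menthyloxymethoxy)-3-[(1E)-3-methylbuta-1,3-dienyl]phenyl}prop-2-en-1-one | COCOc1ccc(/C=C/C(=O)c2ccc(OCO[C@@H]3C[C@H](C)CC[C@H]3C(C)C)c(/C=C/C(C)=C)c2OCO[C@@H]4C[C@H](C)CC[C@H]4C(C)C)c(OCOC)c1 | intermediate
17 | endo adduct: (3S,4R,5S)-1-methylcyclohexene (ring A) with C3 = 2,6-bis(menthyloxymethoxy)-3-[(E)-3-(2,4-bis(methoxymethoxy)phenyl)prop-2-enoyl]phenyl, C4 = 2-hydroxy-4-(methoxymethoxy)-3-(3-methylbut-2-enyl)benzoyl, C5 = 4-(methoxymethoxy)phenyl; 3,4-cis, 4,5-trans | CC(C)=CCc1c(OCOC)ccc(C(=O)[C@H]2[C@@H](c3c(OCO[C@@H]5C[C@H](C)CC[C@H]5C(C)C)ccc(C(=O)/C=C/c4ccc(OCOC)cc4OCOC)c3OCO[C@@H]6C[C@H](C)CC[C@H]6C(C)C)C=C(C)C[C@@H]2c2ccc(OCOC)cc2)c1O | intermediate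
18 | dipotassium phenoxide-enolate of 17 (C4 sp2, either enolate geometry; C3 and C5 as in 17) | CC(C)=CCc1c(OCOC)ccc(C([O-])=C2[C@@H](c3c(OCO[C@@H]5C[C@H](C)CC[C@H]5C(C)C)ccc(C(=O)/C=C/c4ccc(OCOC)cc4OCOC)c3OCO[C@@H]6C[C@H](C)CC[C@H]6C(C)C)C=C(C)C[C@@H]2c2ccc(OCOC)cc2)c1[O-].[K+].[K+] | intermediate
19 | (3S,4S,5S) C4 epimer of 17; 3,4-trans, 4,5-cis; same substituents | CC(C)=CCc1c(OCOC)ccc(C(=O)[C@@H]2[C@@H](c3c(OCO[C@@H]5C[C@H](C)CC[C@H]5C(C)C)ccc(C(=O)/C=C/c4ccc(OCOC)cc4OCOC)c3OCO[C@@H]6C[C@H](C)CC[C@H]6C(C)C)C=C(C)C[C@@H]2c2ccc(OCOC)cc2)c1O | intermediate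
20 | CNP0218862.3, (E)-1-{2,4-dihydroxy-3-[(1S,5S,6S)-6-[2,4-dihydroxy-3-(3-methylbut-2-enyl)benzoyl]-5-(4-hydroxyphenyl)-3-methylcyclohex-2-en-1-yl]phenyl}-3-(2,4-dihydroxyphenyl)prop-2-en-1-one; ring A (3S,4S,5S) | CC(C)=CCc1c(O)ccc(C(=O)[C@@H]2[C@@H](c3c(O)ccc(C(=O)/C=C/c4ccc(O)cc4O)c3O)C=C(C)C[C@@H]2c2ccc(O)cc2)c1O | target

## Step count and risks

Total steps: 11. Longest linear sequence: 7 (steps 4, 5, 6, 8, 9, 10, 11 from compound 1).

Most likely to fail:

**Step 10 (C4 equilibration).** This is the weakest step. Both epimers have one cis vicinal pair, so the equilibrium between 17 and 19 may be close to 1:1 or favour 17, and kinetic protonation on quench is expected to return 17. If the protected-stage equilibrium is poor, the order of the last two operations is changed. The fallback sets out from 17: the acid treatment of step 11 gives the (3S,4R,5S) heptaphenol F4, whose C3 aryl now carries free hydroxyl groups and so has a different conformational balance around C4. It is then equilibrated at C4 through the enol of the hydrogen-bonded o-hydroxyaryl ketone (catalytic HCl in MeOH, 40 °C). Reverse-phase HPLC separates the epimers, unchanged material is resubmitted, and the route is rejoined at 20.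

**Step 9 (cycloaddition and isolation of one of four stereoisomers).** The menthyl acetals are not expected to bias the diene faces, so the two endo adducts form in roughly equal amounts and the desired isomer is at best about a third of the adduct mixture. The (3S,4R,5S) isomer is assigned by ECD after deprotecting an aliquot. If 16 reacts sluggishly or the endo diastereomers of 17 cannot be separated, the cycloaddition is moved ahead of the second chalcone formation. This fallback sets out from 10: Suzuki coupling of 10 with 15 under the step 8 conditions gives the smaller diene ketone 1-{2,4-bis(menthyloxymethoxy)-3-[(1E)-3-methylbuta-1,3-dienyl]phenyl}ethanone F1. The Ag/SiO2 Diels–Alder reaction of F1 with 7 gives the acetyl-bearing endo adduct F2, whose (3S,4R,5S) diastereomer is separated at this lower molecular weight. Claisen–Schmidt condensation of F2 with 11 (KOH, EtOH, through the aldol adduct F3) comes back to the route at 17; any 19 formed by concurrent C4 equilibration is collected as well.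

**Step 11 (global acid deprotection).** Protic acid may cyclise the prenyl group or the ring A alkene onto neighbouring phenols, or close the 2'-hydroxychalcone to a flavanone. In that case the acetals are exchanged for silyl ethers under non-protic conditions. The fallback sets out from 19: triethylsilyl trifluoromethanesulfonate and 2,2'-bipyridyl in CH2Cl2 at 0 °C convert the six aryl acetals and the free phenol into the heptakis(triethylsilyl) ether F5. KF in MeOH at 0 °C then removes the silyl groups near neutral pH and the route is rejoined at 20.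

Further compounds
F1 | step 9 | 1-{2,4-bis(menthyloxymethoxy)-3-[(1E)-3-methylbuta-1,3-dienyl]phenyl}ethanone | CC(=O)c1ccc(OCO[C@@H]2C[C@H](C)CC[C@H]2C(C)C)c(/C=C/C(C)=C)c1OCO[C@@H]3C[C@H](C)CC[C@H]3C(C)C
F2 | step 9 | acetyl-bearing endo adduct, ring A (3S,4R,5S): as 17 but with an acetyl group in place of the 3-arylprop-2-enoyl group | CC(C)=CCc1c(OCOC)ccc(C(=O)[C@H]2[C@@H](c3c(OCO[C@@H]5C[C@H](C)CC[C@H]5C(C)C)ccc(C(C)=O)c3OCO[C@@H]6C[C@H](C)CC[C@H]6C(C)C)C=C(C)C[C@@H]2c2ccc(OCOC)cc2)c1O
F3 | step 9 | aldol adduct of F2 and 11 (either carbinol configuration) | CC(C)=CCc1c(OCOC)ccc(C(=O)[C@H]2[C@@H](c3c(OCO[C@@H]5C[C@H](C)CC[C@H]5C(C)C)ccc(C(=O)CC(O)c4ccc(OCOC)cc4OCOC)c3OCO[C@@H]6C[C@H](C)CC[C@H]6C(C)C)C=C(C)C[C@@H]2c2ccc(OCOC)cc2)c1O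
F4 | step 10 | (3S,4R,5S) heptaphenol, C4 epimer of 20 | CC(C)=CCc1c(O)ccc(C(=O)[C@H]2[C@@H](c3c(O)ccc(C(=O)/C=C/c4ccc(O)cc4O)c3O)C=C(C)C[C@@H]2c2ccc(O)cc2)c1O
F5 | step 11 | heptakis(triethylsilyl) ether of 20 | CC(C)=CCc1c(O[Si](CC)(CC)CC)ccc(C(=O)[C@@H]2[C@@H](c3c(O[Si](CC)(CC)CC)ccc(C(=O)/C=C/c4ccc(O[Si](CC)(CC)CC)cc4O[Si](CC)(CC)CC)c3O[Si](CC)(CC)CC)C=C(C)C[C@@H]2c2ccc(O[Si](CC)(CC)CC)cc2)c1O[Si](CC)(CC)CC
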